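**Plan**

Locants: ring A = C1–C5 + C10, ring B = C5–C10, C11 = ArCH2; methyls on C5, C8, C9; acid chain on C4; isopropylidene on C3; β = face of H-10.
Cuts, last to first: C3=CMe2 (Wittig) and the acid oxidation level; C8–CH3 (cuprate on a C6 enone), C6=O and C11=O then removed; ring B at C5–C6 (radical cyclization); aryl–C11 (aryllithium + lactone); C9–CH3 and C9–C8 (lactone alkylations); C9–C10 and C4–chain (ketone alkylations).
Forward: ring A is elaborated from cyclohexenone, a temporary cis-fused γ-lactone (C11/O–C5) carries the quaternary C9, the arene is joined, and ring B is closed last by the C5–C6 bond.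
Enabling feature: the exocyclic C5=CH2 on ring A is a masked tertiary radical that already holds the C5 methyl carbon and sits 1,6 to the formyl carbon C6 of the C9 side chain; the C5 radical has three σ-bonds (C4, C10, CH3), so it can bond equatorially and give the trans A/B fusion.
Stereochemistry: C3–O (temporary) from a catalytic asymmetric epoxidation; C4 by anti alkylation; C10 by equilibration; C5–O (temporary) by hydride delivery; C9 by convex-face methylation of the lactone; C5 in the key step; C8 by axial cuprate addition.

Key step: step 14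

Remark: the target is taken as drawn, with a trans-fused decalin, H-10 β, C5–CH3 α, C9–CH3 α, C8–CH3 β and the C4 chain α.
Assumption: the silyl ethers may or may not survive the hot alkali of step 18, so fluoride is applied in the same step. Compound 18 may exist as its cyclic hemiketal and is drawn open-chain.

**Route**

Step 1
Reactants: 1 cyclohex-2-en-1-one
Product: 2 (2S,3S)-2,3-epoxycyclohexan-1-one
Conditions: 50% aq. H2O2, 9-amino-9-deoxy-epi-cinchona alkaloid bis(trifluoroacetate) salt (10 mol%, pseudoenantiomer chosen for the (2S,3S) epoxide), dioxane, 30 °C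
Reagents that add atoms: hydrogen peroxide, OO
Why: Amine-salt-catalysed Weitz–Scheffer epoxidation runs through a chiral iminium ion, so the peroxide should add to one enantiotopic face and set C3 and C4 (oxygen on the β face).

Step 2
Reactants: 2 (2S,3S)-2,3-epoxycyclohexan-1-one; 3 tert-butyl(3-iodopropoxy)dimethylsilane
Product: 4 trans-3-hydroxy-2-(3-silyloxypropyl)cyclohexanone
Conditions: Li (2.1 equiv), NH3(l)/THF, −78 °C; then 3, −78 → −33 °C; NH4Cl
Reagents that add atoms: none
Why: Dissolving-metal cleavage of the C4–O bond gives the C4/C5 enolate regiospecifically with the C3 alkoxide intact (reductive alkylation of an α,β-epoxy ketone), and the iodide should alkylate C4 anti to the C3 oxido group, the trans isomer also being the thermodynamic one at this epimerizable centre.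

Step 3
Reactants: 4 trans-3-hydroxy-2-(3-silyloxypropyl)cyclohexanone
Product: 5 bis-silyl ketone
Conditions: t-BuMe2SiOTf, 2,6-lutidine, CH2Cl2, −78 → 0 °C
Reagents that add atoms: tert-butyldimethylsilyl trifluoromethanesulfonate, CC(C)(C)[Si](C)(C)OS(=O)(=O)C(F)(F)F
Why: Silylation under non-basic silyl triflate conditions protects the C3 alcohol without retro-aldol cleavage or elimination of the β-hydroxy ketone.

Step 4
Reactants: 5 bis-silyl ketone; 6 methyl bromoacetate
Product: 8 all-equatorial keto ester, via 2,6-trans keto ester 7 (not isolated)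
Conditions: LiN(iPr)2, THF, −78 °C; 6, DMPU, −78 → −30 °C; then NaOMe (0.1 equiv), MeOH, 0 °C
Reagents that add atoms: none
Why: Kinetic deprotonation takes the unsubstituted α'-methylene C10 instead of the tertiary C4–H, the enolate is alkylated by the bromoacetate, and catalytic methoxide should equilibrate C10 (and C4) to the all-equatorial ketone anchored by the fixed C3 centre, so C10 ends cis to the C4 chain.

Step 5
Reactants: 8 all-equatorial keto ester
Product: 10 cis-fused γ-lactone, via hydroxy ester 9 (not isolated)
Conditions: LiBH(s-Bu)3, THF, −78 → 0 °C; aq. NH4Cl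
Reagents that add atoms: none
Why: The bulky trialkylborohydride should attack from the equatorial direction to give the axial (α) C5 alkoxide cis to both flanking substituents, which closes onto the neighbouring ester by intramolecular acyl substitution to the cis-fused lactone.

Step 6
Reactants: 10 cis-fused γ-lactone; 11 3-bromo-1,1-dimethoxypropane
Product: 12 C9-monoalkylated lactone
Conditions: LiN(iPr)2, THF, −78 °C; 11, NaI (cat.), DMPU, −78 → 0 °C
Reagents that add atoms: none
Why: The enolate of the cis-fused bicyclic lactone should be alkylated on its convex face by the primary halide; the configuration created at C9 is erased in the next step.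

Step 7
Reactants: 12 C9-monoalkylated lactone
Product: 13 C9-quaternary lactone
Conditions: LiN(iPr)2, THF, −78 °C; MeI, −78 → −20 °C
Reagents that add atoms: iodomethane, CI
Why: Re-enolization and methylation should again occur on the convex face, cis to H-10, which pushes the acetal chain to the concave face and sets the quaternary centre C9 as needed in ring B.

Step 8
Reactants: 14 4-methoxy-2-methylphenol
Product: 15 2-bromo-4-methoxy-6-methylphenol
Conditions: Br2, CH2Cl2, 0 °C
Reagents that add atoms: bromine, BrBr
Why: Electrophilic aromatic bromination is directed by the phenol to its only free ortho position, the para position being blocked by the methoxy group.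

Step 9
Reactants: 15 2-bromo-4-methoxy-6-methylphenol
Product: 16 1-bromo-5-methoxy-2-(methoxymethoxy)-3-methylbenzene
Conditions: MeOCH2Cl, i-Pr2NEt, CH2Cl2, 0 °C → rt
Reagents that add atoms: chloromethyl methyl ether, COCCl
Why: O-Alkylation of the phenol gives an acetal that tolerates organolithium, hydride, cuprate and hot base and supports the later bromine–lithium exchange by chelation.

Step 10
Reactants: 16 1-bromo-5-methoxy-2-(methoxymethoxy)-3-methylbenzene; 13 C9-quaternary lactone
Product: 18 C5-hydroxy C11 aryl ketone, via aryllithium 17 (not isolated)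
Conditions: n-BuLi, THF, −78 °C; then 13, −78 → 0 °C; aq. NH4Cl
Reagents that add atoms: none
Why: Bromine–lithium exchange gives the chelated aryllithium, which should add once to the lactone carbonyl C11, a second addition being blocked by the adjacent quaternary C9, so work-up gives the ring-opened hydroxy ketone.

Step 11
Reactants: 18 C5-hydroxy C11 aryl ketone
Product: 19 C5,C11-diketone
Conditions: Dess–Martin periodinane, CH2Cl2, rt
Reagents that add atoms: none
Why: Dess–Martin oxidation converts the secondary C5 alcohol into the ketone under near-neutral conditions that leave the α-centres C4 and C10, both equatorial, untouched.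

Step 12
Reactants: 19 C5,C11-diketone
Product: 20 C5-methylene acetal
Conditions: Cp2TiMe2, toluene, 70 °C, dark
Reagents that add atoms: dimethyltitanocene, C[Ti](C)(C1C=CC=C1)C1C=CC=C1
Why: Petasis methylenation through Cp2Ti=CH2 is non-basic, so the enolizable β-silyloxy cyclohexanone should be olefinated without epimerization or elimination, while the aryl ketone shielded by the quaternary C9 should not react.

Step 13
Reactants: 20 C5-methylene acetal
Product: 21 C5-methylene C6-aldehyde
Conditions: LiBF4, MeCN/H2O (98:2), rt
Reagents that add atoms: water, O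
Why: The acyclic dimethyl acetal is hydrolysed under mild Lewis-acid assistance that should leave the silyl ethers, the aryl acetal and the exocyclic alkene unchanged.

Step 14
Reactants: 21 C5-methylene C6-aldehyde
Product: 22 trans-decalin C6-alcohol
Conditions: Fe(acac)3 (0.5 equiv), PhSiH3 (3 equiv), EtOH/ethylene glycol, 60 °C, argon
Reagents that add atoms: none
Why: The iron hydride formed from Fe(acac)3 and PhSiH3 transfers a hydrogen atom to the terminal carbon of the 1,1-disubstituted C5=CH2 alkene, creating the C5 methyl group and a tertiary C5 radical that adds to the formyl carbon C6; the alkoxy radical is then reduced and protonated and the silane regenerates the hydride. The closest known reaction types are the iron-hydride reductive cyclization of alkene-tethered ketones, the iron-catalysed radical addition of unactivated alkenes to aldehydes and tin-hydride 6-exo cyclizations onto aldehydes. Ring B is closed in the 6-exo-trig mode onto the C=O group by the C5–C6 bond. The quaternary centre C5 is controlled by a chair-like transition state in which the tether leaves C10 equatorially and the planar C5 radical bonds to C6 in the equatorial direction, so the methyl group should end axial and anti to H-10 (trans fusion), with reversible carbonyl addition favouring this arrangement; the C6 carbinol centre is not controlled and is erased in step 15. The step needs chemoselectivity for one alkene and one carbonyl, secured because no other C=C bond is present, the aryl ketone C11 could only close a four-membered ring and the aldehyde is the best radical acceptor; cyclization must also outrun reduction of the radical, which the 1,6-relationship held on ring A should ensure.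

Step 15
Reactants: 22 trans-decalin C6-alcohol
Product: 23 C6-ketone
Conditions: Dess–Martin periodinane, CH2Cl2, rt
Reagents that add atoms: none
Why: Dess–Martin oxidation removes the uncontrolled C6 carbinol centre and gives the ketone that activates C7 and C8.

Step 16
Reactants: 23 C6-ketone
Product: 24 C7=C8 enone
Conditions: LiN(iPr)2, THF, −78 °C; then N-tert-butylbenzenesulfinimidoyl chloride, −78 °C
Reagents that add atoms: none
Why: The C6 ketone can enolize only toward C7 because C5 is quaternary, and Mukaiyama dehydrogenation of the lithium enolate should give the enone at low temperature.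

Step 17
Reactants: 24 C7=C8 enone
Product: 25 C8-methyl diketone
Conditions: Me2CuLi, Et2O, −40 → 0 °C; aq. NH4Cl
Reagents that add atoms: lithium dimethylcuprate, [Li+].C[Cu-]C
Why: The Gilman cuprate should add to C8 along the axial trajectory on the β face, anti to the axial C9 methyl that blocks the α face, so the new C8 methyl is axial and trans to the C9 methyl as in the target.

Step 18
Reactants: 25 C8-methyl diketone
Product: 27 C3,chain diol, via bis-silyl ether 26 (not isolated)
Conditions: N2H4·H2O, KOH, diethylene glycol, 130 → 200 °C; then Bu4NF, THF, rt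
Reagents that add atoms: none
Why: Wolff–Kishner reduction through the hydrazones converts the C6 ketone and the aryl ketone C11 into methylene groups (C8 is β to C6 and cannot epimerize), and fluoride then cleaves both silyl ethers.

Step 19
Reactants: 27 C3,chain diol
Product: 28 C3-ketone primary alcohol
Conditions: Al(Oi-Pr)3, acetone/toluene, reflux
Reagents that add atoms: none
Why: Oppenauer oxidation is selective for the secondary C3 alcohol over the primary one, which avoids lactol and lactone formation between the two oxygens; C4, now α to the ketone, already has the more stable equatorial configuration.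

Step 20
Reactants: 28 C3-ketone primary alcohol
Product: 29 isopropylidene primary alcohol
Conditions: [i-PrPPh3]I, KN(SiMe3)2, toluene, 0 → 90 °C; aq. NH4Cl
Reagents that add atoms: isopropyltriphenylphosphonium iodide, CC(C)[P+](c1ccccc1)(c1ccccc1)c1ccccc1.[I-]
Why: Wittig olefination with the unstabilized isopropylidene ylide places the tetrasubstituted alkene regiospecifically at C3, the primary alcohol being carried as its alkoxide.

Step 21
Reactants: 29 isopropylidene primary alcohol
Product: 30 acetal-protected acid
Conditions: TEMPO (cat.), PhI(OAc)2, MeCN/H2O, rt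
Reagents that add atoms: water, O
Why: The nitroxyl-catalysed oxidation takes the primary alcohol through the aldehyde hydrate to the acid and should not touch the tetrasubstituted alkene or the protected arene.

Step 22
Reactants: 30 acetal-protected acid
Product: 31 target
Conditions: 6 M HCl (aq)/THF, 40 °C
Reagents that add atoms: none
Why: Aqueous acid hydrolyses the aryl methoxymethyl acetal under conditions mild enough to keep the isopropylidene group in place, releasing the phenol.

**Compound list**

1 | cyclohex-2-en-1-one | O=C1C=CCCC1 | starting material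
2 | (2S,3S)-2,3-epoxycyclohexan-1-one | O=C1CCC[C@@H]2O[C@H]12 | intermediate
3 | tert-butyl(3-iodopropoxy)dimethylsilane | ICCCO[Si](C)(C)C(C)(C)C | starting material
4 | (2R,3S)-2-{3-[(tert-butyldimethylsilyl)oxy]propyl}-3-hydroxycyclohexan-1-one (trans) | O=C1CCC[C@H](O)[C@H]1CCCO[Si](C)(C)C(C)(C)C | intermediate
5 | (2R,3S)-3-[(tert-butyldimethylsilyl)oxy]-2-{3-[(tert-butyldimethylsilyl)oxy]propyl}cyclohexan-1-one | O=C1CCC[C@H](O[Si](C)(C)C(C)(C)C)[C@H]1CCCO[Si](C)(C)C(C)(C)C | intermediate
6 | methyl bromoacetate | COC(=O)CBr | starting material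
7 | methyl 2-[(1S,3R,4S)-4-silyloxy-3-(3-silyloxypropyl)-2-oxocyclohexyl]acetate (silyl = t-BuMe2Si; 2,6-trans, kinetic C10 epimer) | COC(=O)C[C@@H]1CC[C@H](O[Si](C)(C)C(C)(C)C)[C@@H](CCCO[Si](C)(C)C(C)(C)C)C1=O | intermediate
8 | methyl 2-[(1R,3R,4S)-4-silyloxy-3-(3-silyloxypropyl)-2-oxocyclohexyl]acetate (all substituents equatorial) | COC(=O)C[C@H]1CC[C@H](O[Si](C)(C)C(C)(C)C)[C@@H](CCCO[Si](C)(C)C(C)(C)C)C1=O | intermediate
9 | methyl 2-[(1R,2S,3S,4S)-2-hydroxy-4-silyloxy-3-(3-silyloxypropyl)cyclohexyl]acetate (C5–OH α, formed as the lithium alkoxide) | COC(=O)C[C@H]1CC[C@H](O[Si](C)(C)C(C)(C)C)[C@@H](CCCO[Si](C)(C)C(C)(C)C)[C@H]1O | intermediate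
10 | (3aR,6S,7S,7aS)-6-silyloxy-7-(3-silyloxypropyl)hexahydro-1-benzofuran-2(3H)-one (cis-fused) | O=C1C[C@H]2CC[C@H](O[Si](C)(C)C(C)(C)C)[C@@H](CCCO[Si](C)(C)C(C)(C)C)[C@H]2O1 | intermediate
11 | 3-bromo-1,1-dimethoxypropane | COC(CCBr)OC | starting material
12 | (3R,3aR,6S,7S,7aS)-3-(3,3-dimethoxypropyl) derivative of lactone 10 (chain cis to H-3a) | O=C1[C@H](CCC(OC)OC)[C@H]2CC[C@H](O[Si](C)(C)C(C)(C)C)[C@@H](CCCO[Si](C)(C)C(C)(C)C)[C@H]2O1 | intermediate
13 | (3S,3aR,6S,7S,7aS)-3-(3,3-dimethoxypropyl)-3-methyl derivative of lactone 10 (methyl cis to H-3a) | O=C1[C@@](C)(CCC(OC)OC)[C@H]2CC[C@H](O[Si](C)(C)C(C)(C)C)[C@@H](CCCO[Si](C)(C)C(C)(C)C)[C@H]2O1 | intermediate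
14 | 4-methoxy-2-methylphenol | COc1ccc(O)c(C)c1 | starting material
15 | 2-bromo-4-methoxy-6-methylphenol | COc1cc(C)c(O)c(Br)c1 | intermediate
16 | 1-bromo-5-methoxy-2-(methoxymethoxy)-3-methylbenzene | COc1cc(C)c(OCOC)c(Br)c1 | intermediate
17 | [5-methoxy-2-(methoxymethoxy)-3-methylphenyl]lithium | COc1cc(C)c(OCOC)c([Li])c1 | intermediate
18 | C11 aryl ketone; C9 bears CH3, the 3,3-dimethoxypropyl chain (C8–C6) and ring A at C10; ring A: C5–OH α, C4 3-silyloxypropyl α, C3–OSi β | COc1cc(C)c(OCOC)c(C(=O)[C@@](C)(CCC(OC)OC)[C@H]2CC[C@H](O[Si](C)(C)C(C)(C)C)[C@@H](CCCO[Si](C)(C)C(C)(C)C)[C@H]2O)c1 | intermediate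
19 | as 18 with C5 ketone (C5,C11-diketone) | COc1cc(C)c(OCOC)c(C(=O)[C@@](C)(CCC(OC)OC)[C@H]2CC[C@H](O[Si](C)(C)C(C)(C)C)[C@@H](CCCO[Si](C)(C)C(C)(C)C)C2=O)c1 | intermediate
20 | as 19 with C5=CH2 in place of the C5 ketone | COc1cc(C)c(OCOC)c(C(=O)[C@@](C)(CCC(OC)OC)[C@H]2CC[C@H](O[Si](C)(C)C(C)(C)C)[C@@H](CCCO[Si](C)(C)C(C)(C)C)C2=C)c1 | intermediate
21 | as 20 with the acetal hydrolysed to the C6 aldehyde (cyclization substrate) | COc1cc(C)c(OCOC)c(C(=O)[C@@](C)(CCC=O)[C@H]2CC[C@H](O[Si](C)(C)C(C)(C)C)[C@@H](CCCO[Si](C)(C)C(C)(C)C)C2=C)c1 | intermediate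
22 | trans-decalin: C5–CH3 α, H-10 β, C6–OH (either epimer), C9–CH3 α, C9–C(=O)Ar β, C4 3-silyloxypropyl α, C3–OSi β | COc1cc(C)c(OCOC)c(C(=O)[C@]2(C)[C@H]3CC[C@H](O[Si](C)(C)C(C)(C)C)[C@@H](CCCO[Si](C)(C)C(C)(C)C)[C@]3(C)C(O)CC2)c1 | intermediate
23 | as 22 with C6 ketone | COc1cc(C)c(OCOC)c(C(=O)[C@]2(C)[C@H]3CC[C@H](O[Si](C)(C)C(C)(C)C)[C@@H](CCCO[Si](C)(C)C(C)(C)C)[C@]3(C)C(=O)CC2)c1 | intermediate
24 | as 23 with C7=C8 double bond (enone) | COc1cc(C)c(OCOC)c(C(=O)[C@]2(C)[C@H]3CC[C@H](O[Si](C)(C)C(C)(C)C)[C@@H](CCCO[Si](C)(C)C(C)(C)C)[C@]3(C)C(=O)C=C2)c1 | intermediate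
25 | as 23 with C8–CH3 β (axial) | COc1cc(C)c(OCOC)c(C(=O)[C@]2(C)[C@H]3CC[C@H](O[Si](C)(C)C(C)(C)C)[C@@H](CCCO[Si](C)(C)C(C)(C)C)[C@]3(C)C(=O)C[C@@H]2C)c1 | intermediate
26 | as 25 with C6 and C11 as CH2 (bis-silyl ether) | COc1cc(C)c(OCOC)c(C[C@]2(C)[C@H]3CC[C@H](O[Si](C)(C)C(C)(C)C)[C@@H](CCCO[Si](C)(C)C(C)(C)C)[C@]3(C)CC[C@@H]2C)c1 | intermediate
27 | as 26 with free C3–OH (β) and free 3-hydroxypropyl chain | COc1cc(C)c(OCOC)c(C[C@]2(C)[C@H]3CC[C@H](O)[C@@H](CCCO)[C@]3(C)CC[C@@H]2C)c1 | intermediate
28 | as 27 with C3 ketone | COc1cc(C)c(OCOC)c(C[C@]2(C)[C@H]3CCC(=O)[C@@H](CCCO)[C@]3(C)CC[C@@H]2C)c1 | intermediate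
29 | as 28 with C3=C(CH3)2 | COc1cc(C)c(OCOC)c(C[C@]2(C)[C@H]3CCC(=C(C)C)[C@@H](CCCO)[C@]3(C)CC[C@@H]2C)c1 | intermediate
30 | methoxymethyl ether of the target (chain oxidized to CO2H) | COc1cc(C)c(OCOC)c(C[C@]2(C)[C@H]3CCC(=C(C)C)[C@@H](CCC(=O)O)[C@]3(C)CC[C@@H]2C)c1 | intermediate
31 | CNP0299684.1 | COc1cc(C)c(O)c(C[C@]2(C)[C@H]3CCC(=C(C)C)[C@@H](CCC(=O)O)[C@]3(C)CC[C@@H]2C)c1 | target

**Count and risks**

Total: 22 steps. Longest linear sequence: 20 steps (steps 1–7 and 10–22, from 1 to 31).

Step 14 is the most exposed. Reduction of the tertiary C5 radical, reversal of its addition to the formyl group, or an incomplete preference for the trans ring fusion could each erode it. The fallback sets out from 21 and returns at 23, so step 15 is skipped. The aldehyde would be condensed with NH2OH·HCl in pyridine to the aldoxime F1 and dehydrated (2,4,6-trichloro-1,3,5-triazine, DMF) to the nitrile F2. The same Fe(acac)3/PhSiH3 conditions then close ring B by irreversible 6-exo-dig addition of the C5 radical to the nitrile carbon, and the cyclic ketimine F3 is hydrolysed on acidic work-up to 23.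

Step 2 may fail because C-alkylation of the oxido enolate by an unactivated iodide competes with proton transfer and over-reduction. The fallback sets out from 1 and returns at 4. Iodination (I2, pyridine) gives 2-iodocyclohex-2-en-1-one F4. B-alkyl Suzuki coupling with the 9-BBN adduct of allyl tert-butyldimethylsilyl ether (PdCl2(dppf), K3PO4) gives the 2-alkyl enone F5. Copper-catalysed asymmetric conjugate borylation (B2pin2, CuCl, NaOt-Bu, chiral bisphosphine, MeOH) with thermodynamic α-protonation gives the trans β-boryl ketone F6, and NaBO3 oxidation with retention gives 4.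

Step 20 may fail because enolization of the hindered ketone, with epimerization at C4, can outpace ylide addition. The fallback sets out from 28 and returns at 29 with no new compound (F0): a mixed McMurry coupling with excess acetone (TiCl4, Zn, pyridine, THF, reflux) forms the isopropylidene group by reductive carbonyl coupling under non-basic conditions.

Further compounds
F1 | step 14 | aldoxime of 21 (C6 as CH=NOH) | COc1cc(C)c(OCOC)c(C(=O)[C@@](C)(CCC=NO)[C@H]2CC[C@H](O[Si](C)(C)C(C)(C)C)[C@@H](CCCO[Si](C)(C)C(C)(C)C)C2=C)c1
F2 | step 14 | nitrile from 21 (C6 as C≡N) | COc1cc(C)c(OCOC)c(C(=O)[C@@](C)(CCC#N)[C@H]2CC[C@H](O[Si](C)(C)C(C)(C)C)[C@@H](CCCO[Si](C)(C)C(C)(C)C)C2=C)c1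
F3 | step 14 | C6 ketimine corresponding to 23 | COc1cc(C)c(OCOC)c(C(=O)[C@]2(C)[C@H]3CC[C@H](O[Si](C)(C)C(C)(C)C)[C@@H](CCCO[Si](C)(C)C(C)(C)C)[C@]3(C)C(=N)CC2)c1
F4 | step 2 | 2-iodocyclohex-2-en-1-one | O=C1CCCC=C1I
F5 | step 2 | 2-{3-[(tert-butyldimethylsilyl)oxy]propyl}cyclohex-2-en-1-one | O=C1CCCC=C1CCCO[Si](C)(C)C(C)(C)C
F6 | step 2 | trans-3-(4,4,5,5-tetramethyl-1,3,2-dioxaborolan-2-yl)-2-{3-[(tert-butyldimethylsilyl)oxy]propyl}cyclohexan-1-one | O=C1CCC[C@H](B2OC(C)(C)C(C)(C)O2)[C@H]1CCCO[Si](C)(C)C(C)(C)C
F0 | step 20 | none | none
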